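**Retrosynthetic overview**

- The strategy rests on the oxolane's C3 carbinol carbon lying between the O1–C2 and C4–C5 ring bonds: C5 and O1 come from an aldehyde, C4–C3–C2 from an α-chiral allylsilane whose silicon ends on C3 as the latent hydroxyl.
- Late disconnections: phenols from benzyl ethers; the C1′ aryl ketone from hydration of an aryl alkyne; the cis C3–OH from a trans C3–SiMe2Ph group (Tamao–Fleming oxidation, then oxidation and bulky-hydride reduction).
- The only ring, the oxolane, is closed in one operation by a BF3-promoted [3+2] annulation of the (S)-allylsilane with the aryl ynal (C4–C5 first, then O1–C2 with 1,2-silyl shift).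
- The allylsilane comes from eugenol (benzylation, acrylate cross-metathesis, reduction, phosphate, Cu-catalysed enantioselective SN2′ silylation); the ynal comes from O-benzylvanillin (Corey–Fuchs, formylation).

Key step: step 8

Assumption: O-benzylvanillin is bought, and in step 5 the antipode of the chiral NHC ligand that delivers the (S)-silane is used; its sense of induction on this substrate is to be confirmed on a sample (oxidation to the allylic alcohol, Mosher analysis).

**Route**

Step 1
Reactants: 1 eugenol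
Product: 2 4-allyl-1-(benzyloxy)-2-methoxybenzene
Conditions: BnBr, K2CO3, acetone, reflux
Reagents that add atoms: benzyl bromide, BrCc1ccccc1
Why: Williamson ether synthesis puts a benzyl group on the phenol so that it survives the Lewis-acidic and basic steps and is freed at the end by hydrogenolysis.

Step 2
Reactants: 2 4-allyl-1-(benzyloxy)-2-methoxybenzene; 3 methyl acrylate
Product: 4 methyl (2E)-4-[4-(benzyloxy)-3-methoxyphenyl]but-2-enoate
Conditions: methyl acrylate (3 equiv), Hoveyda–Grubbs II (2 mol %), 1,4-benzoquinone (10 mol %), CH2Cl2, 40 °C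
Reagents that add atoms: none
Why: Olefin cross-metathesis of a type I allylarene with a type II acrylate favours the cross product and should give the E-enoate, which fixes the alkene geometry needed for the enantioselective silylation (benzoquinone suppresses alkene migration).

Step 3
Reactants: 4 methyl (2E)-4-[4-(benzyloxy)-3-methoxyphenyl]but-2-enoate
Product: 5 (2E)-4-[4-(benzyloxy)-3-methoxyphenyl]but-2-en-1-ol
Conditions: DIBAL-H (2.5 equiv), CH2Cl2, −78 °C; Rochelle salt work-up
Reagents that add atoms: none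
Why: DIBAL-H reduces the conjugated ester by 1,2-addition to the allylic alcohol without touching the E-alkene or the benzyl ether.

Step 4
Reactants: 5 (2E)-4-[4-(benzyloxy)-3-methoxyphenyl]but-2-en-1-ol
Product: 6 (2E)-4-[4-(benzyloxy)-3-methoxyphenyl]but-2-en-1-yl diethyl phosphate
Conditions: ClP(O)(OEt)2, Et3N, DMAP (cat.), CH2Cl2, 0 °C
Reagents that add atoms: diethyl chlorophosphate, CCOP(=O)(Cl)OCC
Why: O-phosphorylation of the primary allylic alcohol installs the leaving group used in copper-catalysed allylic substitution.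

Step 5
Reactants: 6 (2E)-4-[4-(benzyloxy)-3-methoxyphenyl]but-2-en-1-yl diethyl phosphate; 7 (dimethylphenylsilyl)boronic acid pinacol ester
Product: 8 (S)-[1-(4-benzyloxy-3-methoxyphenyl)but-3-en-2-yl]dimethyl(phenyl)silane
Conditions: chiral NHC–CuCl precatalyst (5 mol %), NaOMe (1.5 equiv), CH2Cl2, 0 °C
Reagents that add atoms: none
Why: Copper-catalysed enantioselective allylic substitution, in which a silylcopper formed by alkoxide-induced Si–B transmetalation adds SN2′ (γ-selectively) to the E-allylic phosphate and the chiral NHC ligand selects the alkene face so that the new C–Si stereocentre is S.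

Step 6
Reactants: 9 4-(benzyloxy)-3-methoxybenzaldehyde
Product: 10 1-(benzyloxy)-4-(2,2-dibromoethenyl)-2-methoxybenzene
Conditions: CBr4, PPh3, CH2Cl2, 0 °C
Reagents that add atoms: carbon tetrabromide, BrC(Br)(Br)Br
Why: Corey–Fuchs (Ramirez) dibromo-olefination of the aryl aldehyde by the ylide made in the flask from CBr4 and PPh3.

Step 7
Reactants: 10 1-(benzyloxy)-4-(2,2-dibromoethenyl)-2-methoxybenzene
Product: 12 3-[4-(benzyloxy)-3-methoxyphenyl]prop-2-ynal, via lithium arylacetylide 11 (not isolated)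
Conditions: n-BuLi (2.1 equiv), THF, −78 °C; then DMF, −78 → 0 °C; inverse quench into cold aq. KH2PO4
Reagents that add atoms: N,N-dimethylformamide, CN(C)C=O; n-butyllithium, [Li]CCCC (lithium of 11 only)
Why: Second stage of the Corey–Fuchs sequence, in which bromine–lithium exchange, Fritsch–Buttenberg–Wiechell rearrangement and deprotonation give the lithium acetylide, which is formylated by DMF and released as the ynal on the buffered quench.

Step 8
Reactants: 8 (S)-[1-(4-benzyloxy-3-methoxyphenyl)but-3-en-2-yl]dimethyl(phenyl)silane; 12 3-[4-(benzyloxy)-3-methoxyphenyl]prop-2-ynal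
Product: 13 [(2R,3S,5R)-2-{[4-(benzyloxy)-3-methoxyphenyl]methyl}-5-{[4-(benzyloxy)-3-methoxyphenyl]ethynyl}oxolan-3-yl]dimethyl(phenyl)silane
Conditions: BF3·OEt2 (1.1 equiv), 4 Å MS, CH2Cl2, −78 °C; Et3N then aq. NaHCO3 at −78 °C
Reagents that add atoms: none
Why: BF3 activates the ynal, the terminal alkene carbon of 8 adds to the carbonyl carbon on the alkene face anti to silicon (anti-SE′, forming C4–C5), and the resulting β-silyl cation is held as a silicon-bridged ion. The BF3-bound alkoxide then opens this bridge at its distal carbon C2 with inversion while silicon completes its 1,2-shift to C3; this is a five-membered O1–C2 closure (endo-mode opening of the three-membered ring, as for epoxides) that competes with loss of silicon to a simple homoallyl alcohol. The closest known reaction type is the Lewis acid-promoted [3+2] annulation of α-substituted allylsilanes with aldehydes to 3-silyl tetrahydrofurans. C2 is R because the S C–Si bond is replaced by C–O with inversion, and C3 carries silicon trans to the C2 arylmethyl group because that group sits anti to the vinyl terminus (A1,3-minimised conformer, E-like bridged ion) and addition across C2–C3 is anti. C5 is set in the C–C bond-forming step by an open synclinal transition state with the BF3-bound oxygen gauche to the alkene on the C2 side, BF3 pointing away from the silane and the slim alkynyl group over the C3–H, which should lead to the 2,5-cis ring. The step needs annulation over allylation and 1,2- over 1,4-addition; the low temperature, the non-nucleophilic counter-ion, the phenyldimethylsilyl group and the hard aldehyde carbon are relied on for both.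

Step 9
Reactants: 13 [(2R,3S,5R)-2-{[4-(benzyloxy)-3-methoxyphenyl]methyl}-5-{[4-(benzyloxy)-3-methoxyphenyl]ethynyl}oxolan-3-yl]dimethyl(phenyl)silane
Product: 14 (2R,3S,5R)-2-{[4-(benzyloxy)-3-methoxyphenyl]methyl}-5-{[4-(benzyloxy)-3-methoxyphenyl]ethynyl}oxolan-3-ol
Conditions: t-BuOOH (in decane, excess over KH), KH, NMP, rt; then 13, TBAF, 70 °C
Reagents that add atoms: tert-butyl hydroperoxide, CC(C)(C)OO
Why: Tamao–Fleming oxidation in its nucleophilic form (basic hydroperoxide with fluoride activation) cleaves phenyl from silicon and moves the ring carbon from silicon to oxygen with retention, so C3–OH stays trans to the C2 arylmethyl group, and no electrophile or strong acid meets the electron-rich rings, the alkyne or the β-alkoxysilane.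

Step 10
Reactants: 14 (2R,3S,5R)-2-{[4-(benzyloxy)-3-methoxyphenyl]methyl}-5-{[4-(benzyloxy)-3-methoxyphenyl]ethynyl}oxolan-3-ol
Product: 15 (2R,5R)-2-{[4-(benzyloxy)-3-methoxyphenyl]methyl}-5-{[4-(benzyloxy)-3-methoxyphenyl]ethynyl}oxolan-3-one
Conditions: Dess–Martin periodinane, NaHCO3, CH2Cl2, 0 °C → rt; crude ketone used at once
Reagents that add atoms: none
Why: Dess–Martin oxidation of the secondary alcohol under buffered neutral conditions erases the wrongly configured C3 centre without epimerising C2 or opening the ring.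

Step 11
Reactants: 15 (2R,5R)-2-{[4-(benzyloxy)-3-methoxyphenyl]methyl}-5-{[4-(benzyloxy)-3-methoxyphenyl]ethynyl}oxolan-3-one
Product: 16 (2R,3R,5R)-2-{[4-(benzyloxy)-3-methoxyphenyl]methyl}-5-{[4-(benzyloxy)-3-methoxyphenyl]ethynyl}oxolan-3-ol
Conditions: L-Selectride, THF, −78 °C; aqueous work-up
Reagents that add atoms: none
Why: Bulky-hydride (L-Selectride) reduction delivers hydride to the ketone face opposite the cis C2 and C5 substituents, so the new C3–OH should be cis to both (3R).

Step 12
Reactants: 16 (2R,3R,5R)-2-{[4-(benzyloxy)-3-methoxyphenyl]methyl}-5-{[4-(benzyloxy)-3-methoxyphenyl]ethynyl}oxolan-3-ol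
Product: 17 1-[4-(benzyloxy)-3-methoxyphenyl]-2-[(2R,4R,5R)-5-{[4-(benzyloxy)-3-methoxyphenyl]methyl}-4-hydroxyoxolan-2-yl]ethan-1-one
Conditions: [(JohnPhos)Au(MeCN)]SbF6 (5 mol %), 1,4-dioxane/H2O (10:1), rt → 50 °C
Reagents that add atoms: water, O
Why: Gold(I)-catalysed Markovnikov hydration places oxygen on the alkyne carbon bearing the 4-alkoxyaryl group (charge stabilised by the para oxygen, the other carbon deactivated by the ring oxygen), and should the cis C3–OH add first at that same carbon, the enol ether formed hydrolyses to the same ketone.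

Step 13
Reactants: 17 1-[4-(benzyloxy)-3-methoxyphenyl]-2-[(2R,4R,5R)-5-{[4-(benzyloxy)-3-methoxyphenyl]methyl}-4-hydroxyoxolan-2-yl]ethan-1-one
Product: 18 Renealtin A
Conditions: H2 (1 atm), 10 % Pd/C, EtOAc, rt, stopped at full debenzylation
Reagents that add atoms: none
Why: Palladium-catalysed hydrogenolysis cleaves both aryl benzyl ethers under neutral conditions that should leave the electron-rich aryl ketone, the β-alkoxy ketone and the three stereocentres untouched.

**Compound list**

1 | eugenol (4-allyl-2-methoxyphenol) | COc1cc(CC=C)ccc1O | starting material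
2 | 4-allyl-1-(benzyloxy)-2-methoxybenzene | COc1cc(CC=C)ccc1OCc1ccccc1 | intermediate
3 | methyl acrylate | C=CC(=O)OC | starting material
4 | methyl (2E)-4-[4-(benzyloxy)-3-methoxyphenyl]but-2-enoate | COC(=O)/C=C/Cc1ccc(OCc2ccccc2)c(OC)c1 | intermediate
5 | (2E)-4-[4-(benzyloxy)-3-methoxyphenyl]but-2-en-1-ol | OC/C=C/Cc1ccc(OCc2ccccc2)c(OC)c1 | intermediate
6 | (2E)-4-[4-(benzyloxy)-3-methoxyphenyl]but-2-en-1-yl diethyl phosphate | CCOP(=O)(OCC)OC/C=C/Cc1ccc(OCc2ccccc2)c(OC)c1 | intermediate
7 | (dimethylphenylsilyl)boronic acid pinacol ester | CC1(C)OB(OC1(C)C)[Si](C)(C)c1ccccc1 | starting material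
8 | (S)-[1-(4-benzyloxy-3-methoxyphenyl)but-3-en-2-yl]dimethyl(phenyl)silane | COc1cc(C[C@@H](C=C)[Si](C)(C)c2ccccc2)ccc1OCc1ccccc1 | intermediate
9 | 4-(benzyloxy)-3-methoxybenzaldehyde | COc1cc(C=O)ccc1OCc1ccccc1 | starting material
10 | 1-(benzyloxy)-4-(2,2-dibromoethenyl)-2-methoxybenzene | COc1cc(C=C(Br)Br)ccc1OCc1ccccc1 | intermediate
11 | lithium [4-(benzyloxy)-3-methoxyphenyl]acetylide (not isolated) | [Li]C#Cc1ccc(OCc2ccccc2)c(OC)c1 | intermediate
12 | 3-[4-(benzyloxy)-3-methoxyphenyl]prop-2-ynal | O=CC#Cc1ccc(OCc2ccccc2)c(OC)c1 | intermediate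
13 | [(2R,3S,5R)-2-{[4-(benzyloxy)-3-methoxyphenyl]methyl}-5-{[4-(benzyloxy)-3-methoxyphenyl]ethynyl}oxolan-3-yl]dimethyl(phenyl)silane (2,5-cis, silicon trans to the C2 group) | COc1cc(C[C@H]2O[C@@H](C#Cc3ccc(OCc4ccccc4)c(OC)c3)C[C@@H]2[Si](C)(C)c2ccccc2)ccc1OCc1ccccc1 | intermediate
14 | (2R,3S,5R)-2-{[4-(benzyloxy)-3-methoxyphenyl]methyl}-5-{[4-(benzyloxy)-3-methoxyphenyl]ethynyl}oxolan-3-ol (OH trans to the C2 group) | COc1cc(C[C@H]2O[C@@H](C#Cc3ccc(OCc4ccccc4)c(OC)c3)C[C@@H]2O)ccc1OCc1ccccc1 | intermediate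
15 | (2R,5R)-2-{[4-(benzyloxy)-3-methoxyphenyl]methyl}-5-{[4-(benzyloxy)-3-methoxyphenyl]ethynyl}oxolan-3-one | COc1cc(C[C@H]2O[C@@H](C#Cc3ccc(OCc4ccccc4)c(OC)c3)CC2=O)ccc1OCc1ccccc1 | intermediate
16 | (2R,3R,5R)-2-{[4-(benzyloxy)-3-methoxyphenyl]methyl}-5-{[4-(benzyloxy)-3-methoxyphenyl]ethynyl}oxolan-3-ol (all-cis) | COc1cc(C[C@H]2O[C@@H](C#Cc3ccc(OCc4ccccc4)c(OC)c3)C[C@H]2O)ccc1OCc1ccccc1 | intermediate
17 | 1-[4-(benzyloxy)-3-methoxyphenyl]-2-[(2R,4R,5R)-5-{[4-(benzyloxy)-3-methoxyphenyl]methyl}-4-hydroxyoxolan-2-yl]ethan-1-one | COc1cc(C[C@H]2O[C@@H](CC(=O)c3ccc(OCc4ccccc4)c(OC)c3)C[C@H]2O)ccc1OCc1ccccc1 | intermediate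
18 | Renealtin A, 1-(4-hydroxy-3-methoxyphenyl)-2-[(2R,4R,5R)-4-hydroxy-5-[(4-hydroxy-3-methoxyphenyl)methyl]oxolan-2-yl]ethan-1-one | COc1cc(C[C@H]2O[C@@H](CC(=O)c3ccc(O)c(OC)c3)C[C@H]2O)ccc1O | target

**Step count**

Total steps: 13. Longest linear sequence: 11 (steps 1–5, then 8–13).

**Steps most likely to fail**

1. Step 8. Silicon may be lost from the β-silyl cation before the alkoxide closes (simple allylation), the slim donor-substituted ynal may discriminate poorly between its faces at C5, and the electron-rich rings may compete as nucleophiles for the activated aldehyde or the bridged cation. The fallback sets out from 8 and comes back at 13. The aryl ynal is replaced by commercial 3-(triisopropylsilyl)prop-2-ynal, which is more electrophilic and carries a bulkier alkyne terminus. The same BF3·OEt2 annulation at −78 °C should give [(2R,3S,5R)-2-{[4-(benzyloxy)-3-methoxyphenyl]methyl}-5-[(triisopropylsilyl)ethynyl]oxolan-3-yl]dimethyl(phenyl)silane F1. TBAF in THF at 0 °C then frees [(2R,3S,5R)-2-{[4-(benzyloxy)-3-methoxyphenyl]methyl}-5-ethynyloxolan-3-yl]dimethyl(phenyl)silane F2. Sonogashira coupling (Pd(PPh3)2Cl2, CuI, Et3N, THF) with 1-(benzyloxy)-4-iodo-2-methoxybenzene F3, made from commercial 4-iodo-2-methoxyphenol with BnBr and K2CO3, returns to 13.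

2. Step 9. Phenyl may leave the hindered ring silicon only slowly, so that the hot basic peroxide medium has time to open the β-alkoxysilane or to degrade the alkyne. The fallback sets out from 13 and comes back at 14, and separates dephenylation from oxidation so that each runs at room temperature. Nucleophilic protodephenylation (t-BuOK, wet DMSO, rt) should give [(2R,3S,5R)-2-{[4-(benzyloxy)-3-methoxyphenyl]methyl}-5-{[4-(benzyloxy)-3-methoxyphenyl]ethynyl}oxolan-3-yl]dimethylsilanol F4. Tamao oxidation of this silanol (H2O2, KF, KHCO3, THF/MeOH, rt) then gives 14 with retention.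

3. Step 12. The cis C3 hydroxyl may add to the proximal alkyne carbon (5-exo) and so lead, after hydrolysis, to the regioisomeric ketone; the Lewis-acidic medium may also trigger retro-oxa-Michael opening that scrambles C5. The fallback sets out from 16 and comes back at 17. Silylation (TBSOTf, 2,6-lutidine, CH2Cl2, −78 °C) gives tert-butyl{[(2R,3R,5R)-2-{[4-(benzyloxy)-3-methoxyphenyl]methyl}-5-{[4-(benzyloxy)-3-methoxyphenyl]ethynyl}oxolan-3-yl]oxy}dimethylsilane F5. The same gold-catalysed hydration, now with the hydroxyl blocked, gives 1-[4-(benzyloxy)-3-methoxyphenyl]-2-[(2R,4R,5R)-5-{[4-(benzyloxy)-3-methoxyphenyl]methyl}-4-[(tert-butyldimethylsilyl)oxy]oxolan-2-yl]ethan-1-one F6. HF·pyridine in THF at 0 °C removes the silyl group without base and gives 17.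

**Further compounds**

F1 | step 8 | [(2R,3S,5R)-2-{[4-(benzyloxy)-3-methoxyphenyl]methyl}-5-[(triisopropylsilyl)ethynyl]oxolan-3-yl]dimethyl(phenyl)silane | COc1cc(C[C@H]2O[C@@H](C#C[Si](C(C)C)(C(C)C)C(C)C)C[C@@H]2[Si](C)(C)c2ccccc2)ccc1OCc1ccccc1
F2 | step 8 | [(2R,3S,5R)-2-{[4-(benzyloxy)-3-methoxyphenyl]methyl}-5-ethynyloxolan-3-yl]dimethyl(phenyl)silane | COc1cc(C[C@H]2O[C@@H](C#C)C[C@@H]2[Si](C)(C)c2ccccc2)ccc1OCc1ccccc1
F3 | step 8 | 1-(benzyloxy)-4-iodo-2-methoxybenzene | COc1cc(I)ccc1OCc1ccccc1
F4 | step 9 | [(2R,3S,5R)-2-{[4-(benzyloxy)-3-methoxyphenyl]methyl}-5-{[4-(benzyloxy)-3-methoxyphenyl]ethynyl}oxolan-3-yl]dimethylsilanol | COc1cc(C[C@H]2O[C@@H](C#Cc3ccc(OCc4ccccc4)c(OC)c3)C[C@@H]2[Si](C)(C)O)ccc1OCc1ccccc1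
F5 | step 12 | tert-butyl{[(2R,3R,5R)-2-{[4-(benzyloxy)-3-methoxyphenyl]methyl}-5-{[4-(benzyloxy)-3-methoxyphenyl]ethynyl}oxolan-3-yl]oxy}dimethylsilane | COc1cc(C[C@H]2O[C@@H](C#Cc3ccc(OCc4ccccc4)c(OC)c3)C[C@H]2O[Si](C)(C)C(C)(C)C)ccc1OCc1ccccc1
F6 | step 12 | 1-[4-(benzyloxy)-3-methoxyphenyl]-2-[(2R,4R,5R)-5-{[4-(benzyloxy)-3-methoxyphenyl]methyl}-4-[(tert-butyldimethylsilyl)oxy]oxolan-2-yl]ethan-1-one | COc1cc(C[C@H]2O[C@@H](CC(=O)c3ccc(OCc4ccccc4)c(OC)c3)C[C@H]2O[Si](C)(C)C(C)(C)C)ccc1OCc1ccccc1
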